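**Strategy.** Everything rests on cutting the C3–C4 bond of the cyclopentanone ring (C1 carbonyl, C2 carrying the cyclopropane, C3 the quaternary carbon with CH3 and the benzylic carbon C1′). C3 is read as the methyl-bearing carbon of a cyclohexene oxide: one Lewis-acid step shifts the ring CH2 onto it, contracts six to five, fixes C3 and releases C1′ as a formyl group 1,3 to the masked C1 ketone. The precursor is the enantioenriched epoxide of 3-methylcyclohex-3-enone ethylene ketal. C1′ is then completed by sparteine-controlled lithiation–borylation, the cis-cyclopropane by a C1–O-tethered carbene, and the phloroglucinol is freed and formylated last.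

Key step: step 3

Labels: ring carbons C1 (carbonyl), C2, C3 (quaternary), C4, C5; C1′ = benzylic carbon; Cb = cyclopropane CH on C2, Ca = cyclopropane CH bearing the chain; Ar = 2,4,6-tris(benzyloxy)phenyl; R* = (S)-ArCH(CH=CMe2)– (the C1′ branch).

Assumption: (+)-sparteine and the L-fructose-derived (ent-)Shi ketone are taken as purchasable reagents; the dioxolane is kept as the ketone mask because a five-membered ketal tolerates both the pH 10.5 epoxidation and an aluminium Lewis acid at −78 °C.

Step 1
Reactants: 1 3-methylcyclohex-2-en-1-one; 2 ethylene glycol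
Product: 3 7-methyl-1,4-dioxaspiro[4.5]dec-7-ene
Conditions: p-TsOH (cat.), benzene, reflux, Dean–Stark
Reagents that add atoms: none
Why: Acid-catalysed ketalisation with removal of water equilibrates through the dienol ether, so the alkene should settle out of conjugation as the trisubstituted ring alkene (deconjugative ketalisation); no stereocentre is formed.

Step 2
Reactants: 3 alkene ketal
Product: 4 (1R,6S)-1-methyl-7-oxabicyclo[4.1.0]heptan-3-one ethylene ketal
Conditions: ent-Shi ketone (L-fructose-derived, 0.3 equiv), Oxone, K2CO3, Bu4NHSO4, MeCN–DMM/aq. Na2B4O7–EDTA (pH 10.5), 0 °C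
Reagents that add atoms: Oxone (potassium peroxymonosulfate), [K+].[O-]S(=O)(=O)OO
Why: Shi asymmetric epoxidation: the chiral dioxirane delivers oxygen through a spiro transition state to one face of the trisubstituted alkene, and since the D-fructose ketone attacks the opposite face in 1-substituted cyclohexenes, the L-series catalyst should set both epoxide carbons as (1R,6S) while the basic buffer protects the ketal.

Step 3
Reactants: 4 epoxy ketal
Product: 5 (S)-7-methyl-1,4-dioxaspiro[4.4]nonane-7-carbaldehyde
Conditions: MABR (2 equiv; preformed from Me3Al and 4-bromo-2,6-di-tert-butylphenol), CH2Cl2, −78 °C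
Reagents that add atoms: none
Why: The aluminium phenoxide binds the epoxide oxygen and stretches the C–O bond at the methyl-bearing carbon C1; as that bond breaks, the ring bond C6–C5 lying anti to it shifts from C6 to C1 and the oxygen left on C6 becomes the formyl group (semipinacol/Meinwald rearrangement). The closest known reaction type is the bulky-aluminium-promoted rearrangement of trisubstituted epoxides to α-quaternary aldehydes, including the contraction of 1-methylcyclohexene oxide to 1-methylcyclopentanecarbaldehyde. The cyclopentane is closed by a suprafacial 1,2-alkyl shift through a three-centre transition state (ring contraction), not by cyclisation of a chain. The new quaternary centre (C3 of the target) is controlled by the epoxide configuration, because the migrating CH2 enters anti to the departing oxygen with inversion, so (1R,6S)-4 should give (S)-5, which corresponds to (R)-C3 of the target. The step needs tertiary rather than secondary C–O cleavage and ring-carbon rather than hydride migration: the methyl group secures the first, and the bulky Lewis acid, which keeps the C6–H bond out of alignment, the second. The dioxolane two bonds away withdraws electron density, which disfavours a free cation and so protects the stereospecificity, and it should survive at −78 °C.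

Step 4
Reactants: 5 aldehyde
Product: 6 [(S)-7-methyl-1,4-dioxaspiro[4.4]nonan-7-yl]methanol
Conditions: NaBH4, MeOH, 0 °C
Reagents that add atoms: none
Why: Borohydride reduction of a non-enolisable aldehyde should leave the quaternary centre untouched.

Step 5
Reactants: 6 primary alcohol
Product: 7 [(S)-7-methyl-1,4-dioxaspiro[4.4]nonan-7-yl]methyl N,N-diisopropylcarbamate
Conditions: i-Pr2NCOCl, Et3N, DMAP (cat.), CH2Cl2, reflux
Reagents that add atoms: N,N-diisopropylcarbamoyl chloride, CC(C)N(C(C)C)C(Cl)=O
Why: O-Carbamoylation (acyl substitution) of the primary alcohol installs the group that directs α-lithiation and later leaves in the 1,2-shift.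

Step 6
Reactants: 8 1,3,5-tris(benzyloxy)benzene
Product: 10 2-[2,4,6-tris(benzyloxy)phenyl]-4,4,5,5-tetramethyl-1,3,2-dioxaborolane, via aryllithium 9 (not isolated)
Conditions: n-BuLi, TMEDA, THF, 0 °C; then i-PrOBpin, −78 °C → rt
Reagents that add atoms: 2-isopropoxy-4,4,5,5-tetramethyl-1,3,2-dioxaborolane, CC(C)OB1OC(C)(C)C(C)(C)O1
Why: Directed ortho-metalation between two alkoxy groups followed by trapping with an alkoxyboronate (DoM–borylation) should give the aryl pinacol boronate.

Step 7
Reactants: 7 carbamate; 10 aryl pinacol boronate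
Product: 13 2-{(S)-[(S)-7-methyl-1,4-dioxaspiro[4.4]nonan-7-yl](Ar)methyl}-4,4,5,5-tetramethyl-1,3,2-dioxaborolane, via lithiated carbamate 11 (not isolated), via boronate complex 12 (not isolated)
Conditions: s-BuLi, (+)-sparteine, Et2O, −78 °C; then 10, −78 °C; then MgBr2·OEt2, −78 °C → reflux
Reagents that add atoms: none
Why: Lithiation–borylation: the s-BuLi/(+)-sparteine complex removes the pro-R hydrogen next to the carbamate oxygen, the boronate adds with retention and the aryl group then shifts from boron to carbon anti to the departing carbamate (1,2-metallate rearrangement with inversion), so C1′ should be set (S) by the diamine rather than by the substrate.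

Step 8
Reactants: 13 benzylic boronic ester
Product: 16 (S)-7-methyl-7-{(S)-3-methyl-1-Ar-but-2-en-1-yl}-1,4-dioxaspiro[4.4]nonane, via alkenylboronate complex 14 (not isolated), via iodoalkyl boronic ester 15 (not isolated)
Conditions: 1-bromo-2-methylprop-1-ene, t-BuLi, Et2O, −78 °C; then 13, THF; then I2, MeOH, −78 °C; then NaOMe, −78 °C → rt
Reagents that add atoms: 1-bromo-2-methylprop-1-ene, CC(C)=CBr
Why: Zweifel olefination: iodination of the alkenyl boronate complex triggers a 1,2-shift of C1′ from boron to carbon with retention, and methoxide-induced elimination of boron and iodide leaves the 2-methylpropenyl group on C1′ without changing its configuration.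

Step 9
Reactants: 16 alkene ketal
Product: 17 (S)-3-methyl-3-R*-cyclopentan-1-one
Conditions: PPTS, acetone–H2O, 55 °C
Reagents that add atoms: water, O
Why: Mild acid-catalysed acetal hydrolysis should free the C1 ketone while the benzyl ethers and the trisubstituted alkene are inert to pyridinium tosylate.

Step 10
Reactants: 17 ketone
Product: 19 (R)-4-methyl-4-R*-cyclopent-2-en-1-one, via silyl enol ether 18 (not isolated)
Conditions: LDA, TMSCl, THF, −78 °C; then Pd(OAc)2, MeCN, rt
Reagents that add atoms: none
Why: Saegusa–Ito oxidation: kinetic deprotonation should occur at C5 because C2 is neopentyl-type and shielded, and palladation of the silyl enol ether with β-hydride elimination from C4 gives the C4=C5 enone, the only enone that the quaternary C3 allows.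

Step 11
Reactants: 20 2-methylpropanal
Product: 21 2-methyl-2-(phenylselanyl)propanal
Conditions: PhSeCl, EtOAc, rt
Reagents that add atoms: benzeneselenenyl chloride, Cl[Se]c1ccccc1
Why: Electrophilic α-selenenylation of the aldehyde through its enol should give the non-enolisable α-seleno aldehyde.

Step 12
Reactants: 19 enone; 21 seleno aldehyde
Product: 23 (4R,5S)-5-[1-hydroxy-2-methyl-2-(phenylselanyl)propyl]-4-methyl-4-R*-cyclopent-2-en-1-one (carbinol epimers), via lithium dienolate 22 (not isolated)
Conditions: LDA, THF, −78 °C; then 21, −78 °C; then H2O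
Reagents that add atoms: none
Why: Aldol addition of a cross-conjugated lithium dienolate: with C5 sp2 and C3 quaternary only C2 can be deprotonated, and the aldehyde should approach C2 anti to the bulky C1′ branch, i.e. cis to the C3 methyl, which sets C2 (the carbinol centre is removed in step 13).

Step 13
Reactants: 23 β-hydroxy selenide
Product: 24 (4R,5R)-4-methyl-5-(2-methylprop-1-en-1-yl)-4-R*-cyclopent-2-en-1-one
Conditions: MsCl, Et3N, cyclohexene (excess), CH2Cl2, 0 °C
Reagents that add atoms: none
Why: β-Hydroxy selenide elimination: after mesylation selenium expels the leaving group as a seleniranium ion that collapses to the alkene strictly between the carbinol carbon and the selenium-bearing carbon, so the β,γ-unsaturated ketone should form without moving the C2 hydrogen, and cyclohexene traps the electrophilic selenium that is released.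

Step 14
Reactants: 24 dienone
Product: 25 (2R,3R)-3-methyl-2-(2-methylprop-1-en-1-yl)-3-R*-cyclopentan-1-one
Conditions: H2 (1 atm), RhCl(PPh3)3 (cat.), benzene–EtOH, rt
Reagents that add atoms: none
Why: Homogeneous hydrogenation with Wilkinson's catalyst should reduce the cis-disubstituted enone alkene and leave the two trisubstituted alkenes and the benzyl ethers untouched.

Step 15
Reactants: 25 ketone
Product: 26 (1S,2R,3R)-3-methyl-2-(2-methylprop-1-en-1-yl)-3-R*-cyclopentan-1-ol
Conditions: L-Selectride, THF, −78 °C; then H2O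
Reagents that add atoms: none
Why: Bulky hydride reduction: the trialkylborohydride should attack C1 from the face opposite the adjacent C2 alkenyl group, so the hydroxyl comes out cis to that group, which is the relationship the tether needs.

Step 16
Reactants: 26 alcohol
Product: 28 diazoacetate of 26, via bromoacetate 27 (not isolated)
Conditions: BrCH2COBr, pyridine, CH2Cl2, 0 °C; then TsNHNHTs, DBU, THF, 0 °C
Reagents that add atoms: bromoacetyl bromide, BrCC(Br)=O; N,N′-ditosylhydrazine, Cc1ccc(cc1)S(=O)(=O)NNS(=O)(=O)c1ccc(C)cc1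
Why: O-Acylation, then N-alkylation of the ditosylhydrazine and double sulfinate elimination (Bamford–Stevens-type diazoacetate synthesis) should give the diazo ester under mild base.

Step 17
Reactants: 28 diazoacetate
Product: 29 tricyclic δ-lactone (C1–O–C(=O)–Ca–Cb–C2) with the gem-dimethylcyclopropane cis-fused at Ca–Cb
Conditions: Rh2(cap)4 (1 mol %), CH2Cl2, reflux, slow addition
Reagents that add atoms: none
Why: Rhodium-carbenoid intramolecular cyclopropanation: the ester tether on C1–O can deliver the carbene only to the alkene face on the C1 side, allylic 1,3-strain holds C2–H eclipsed with the alkene so that this face gives the required configuration at Cb, and the six-membered lactone forces the carbonyl on Ca and C2 on Cb to be cis on the new cyclopropane.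

Step 18
Reactants: 29 lactone
Product: 30 diol (C1–OH and Ca–CH2OH)
Conditions: LiAlH4, THF, 0 °C
Reagents that add atoms: none
Why: Lithium aluminium hydride reduction of the lactone should open it to the diol without touching any stereocentre.

Step 19
Reactants: 30 diol
Product: 31 keto aldehyde (C1 ketone and Ca–CHO)
Conditions: (COCl)2, DMSO, CH2Cl2, −78 °C; then Et3N, −78 → 0 °C
Reagents that add atoms: none
Why: Swern oxidation activates both hydroxyls as alkoxysulfonium salts before base is added, so ketone and aldehyde should appear together and the hydroxy aldehyde cannot close to a lactol and be oxidised back to the lactone.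

Step 20
Reactants: 31 keto aldehyde
Product: 32 (E)-enone (Ca–CH=CH–COCH3)
Conditions: Ph3P=CHCOCH3, toluene, 60 °C
Reagents that add atoms: 1-(triphenylphosphoranylidene)propan-2-one, CC(=O)C=P(c1ccccc1)(c1ccccc1)c1ccccc1
Why: Wittig olefination with a stabilised ylide should react only at the aldehyde and give the (E)-enone, adding the last three chain carbons.

Step 21
Reactants: 32 enedione
Product: 33 tri-O-benzyl diketone with the 2-methylpropenyl group still on C1′
Conditions: H2 (1 atm), RhCl(PPh3)3 (cat.), benzene, rt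
Reagents that add atoms: none
Why: Homogeneous hydrogenation with Wilkinson's catalyst should saturate the disubstituted enone alkene without the ring hydrogenolysis that heterogeneous palladium can cause in vinylcyclopropanes, and the trisubstituted alkene on C1′ is too hindered to react.

Step 22
Reactants: 33 tri-O-benzyl diketone
Product: 34 bis-deformyl macrocarpal N (free phloroglucinol)
Conditions: H2 (1–3 atm), Pd/C, EtOAc–MeOH, rt
Reagents that add atoms: none
Why: Catalytic hydrogenolysis/hydrogenation should remove the three benzyl ethers and saturate the 2-methylpropenyl group to isobutyl under neutral conditions that leave the ketones and the alkyl-substituted cyclopropane alone.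

Step 23
Reactants: 34 alkylphloroglucinol
Product: 36 macrocarpal N, via bis-iminium salt 35 (not isolated)
Conditions: POCl3, DMF, EtOAc, 0 °C → rt; then H2O, 50 °C
Reagents that add atoms: N,N-dimethylformamide, CN(C)C=O; water, O
Why: Vilsmeier–Haack formylation: the two free ring positions of the phloroglucinol are far more nucleophilic than the ketone enols, so the chloroiminium ion should substitute both and hydrolysis gives the dialdehyde.

**Compound list**

1 | 3-methylcyclohex-2-en-1-one | CC1=CC(=O)CCC1 | starting material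
2 | ethylene glycol | OCCO | starting material
3 | 7-methyl-1,4-dioxaspiro[4.5]dec-7-ene (3-methylcyclohex-3-enone ethylene ketal) | CC1=CCCC2(C1)OCCO2 | intermediate
4 | (1R,6S)-1-methyl-7-oxabicyclo[4.1.0]heptan-3-one ethylene ketal | C[C@]12O[C@H]1CCC3(C2)OCCO3 | intermediate
5 | (S)-7-methyl-1,4-dioxaspiro[4.4]nonane-7-carbaldehyde (3-formyl-3-methylcyclopentanone ethylene ketal) | O=C[C@@]1(C)CCC2(C1)OCCO2 | intermediate
6 | [(S)-7-methyl-1,4-dioxaspiro[4.4]nonan-7-yl]methanol | OC[C@@]1(C)CCC2(C1)OCCO2 | intermediate
7 | [(S)-7-methyl-1,4-dioxaspiro[4.4]nonan-7-yl]methyl N,N-diisopropylcarbamate | CC(C)N(C(C)C)C(=O)OC[C@@]1(C)CCC2(C1)OCCO2 | intermediate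
8 | 1,3,5-tris(benzyloxy)benzene | c1c(OCc2ccccc2)cc(OCc2ccccc2)cc1OCc1ccccc1 | starting material
9 | 2,4,6-tris(benzyloxy)phenyllithium | [Li]c1c(OCc2ccccc2)cc(OCc2ccccc2)cc1OCc1ccccc1 | intermediate
10 | 2-[2,4,6-tris(benzyloxy)phenyl]-4,4,5,5-tetramethyl-1,3,2-dioxaborolane | CC1(C)OB(OC1(C)C)c1c(OCc2ccccc2)cc(OCc2ccccc2)cc1OCc1ccccc1 | intermediate
11 | (R)-α-lithio derivative of 7 (held as its (+)-sparteine complex) | [Li][C@@H](OC(=O)N(C(C)C)C(C)C)[C@@]1(C)CCC2(C1)OCCO2 | intermediate
12 | lithium boronate complex from 11 and 10 (boron carries Ar, pinacolate and the carbamoyloxy-bearing C1′) | CC1(C)O[B-](OC1(C)C)(c1c(OCc2ccccc2)cc(OCc2ccccc2)cc1OCc1ccccc1)[C@@H](OC(=O)N(C(C)C)C(C)C)[C@@]1(C)CCC2(C1)OCCO2.[Li+] | intermediate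
13 | 2-{(S)-[(S)-7-methyl-1,4-dioxaspiro[4.4]nonan-7-yl][2,4,6-tris(benzyloxy)phenyl]methyl}-4,4,5,5-tetramethyl-1,3,2-dioxaborolane | CC1(C)OB(OC1(C)C)[C@H](c1c(OCc2ccccc2)cc(OCc2ccccc2)cc1OCc1ccccc1)[C@@]1(C)CCC2(C1)OCCO2 | intermediate
14 | lithium (2-methylprop-1-enyl)boronate complex of 13 | CC(C)=C[B-]1(OC(C)(C)C(C)(C)O1)[C@H](c1c(OCc2ccccc2)cc(OCc2ccccc2)cc1OCc1ccccc1)[C@@]1(C)CCC2(C1)OCCO2.[Li+] | intermediate
15 | β-iodoalkyl boronic ester (C1′–CH(Bpin)–C(I)Me2; configuration at the boron-bearing carbon not relevant) | CC(C)(I)C(B1OC(C)(C)C(C)(C)O1)[C@H](c1c(OCc2ccccc2)cc(OCc2ccccc2)cc1OCc1ccccc1)[C@@]1(C)CCC2(C1)OCCO2 | intermediate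
16 | (S)-7-methyl-7-{(S)-3-methyl-1-[2,4,6-tris(benzyloxy)phenyl]but-2-en-1-yl}-1,4-dioxaspiro[4.4]nonane | CC(C)=C[C@H](c1c(OCc2ccccc2)cc(OCc2ccccc2)cc1OCc1ccccc1)[C@@]1(C)CCC2(C1)OCCO2 | intermediate
17 | (S)-3-methyl-3-{(S)-3-methyl-1-[2,4,6-tris(benzyloxy)phenyl]but-2-en-1-yl}cyclopentan-1-one | CC(C)=C[C@H](c1c(OCc2ccccc2)cc(OCc2ccccc2)cc1OCc1ccccc1)[C@@]1(C)CCC(=O)C1 | intermediate
18 | trimethylsilyl enol ether of 17 with the enol double bond C1=C5 | CC(C)=C[C@H](c1c(OCc2ccccc2)cc(OCc2ccccc2)cc1OCc1ccccc1)[C@@]1(C)CC=C(O[Si](C)(C)C)C1 | intermediate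
19 | (R)-4-methyl-4-{(S)-3-methyl-1-[2,4,6-tris(benzyloxy)phenyl]but-2-en-1-yl}cyclopent-2-en-1-one | CC(C)=C[C@H](c1c(OCc2ccccc2)cc(OCc2ccccc2)cc1OCc1ccccc1)[C@@]1(C)C=CC(=O)C1 | intermediate
20 | 2-methylpropanal | CC(C)C=O | starting material
21 | 2-methyl-2-(phenylselanyl)propanal | CC(C)([Se]c1ccccc1)C=O | intermediate
22 | lithium dienolate of 19 (O–Li on C1; C1=C2 and C4=C5) | CC(C)=C[C@H](c1c(OCc2ccccc2)cc(OCc2ccccc2)cc1OCc1ccccc1)[C@@]1(C)C=CC(O[Li])=C1 | intermediate
23 | (4R,5S)-5-[1-hydroxy-2-methyl-2-(phenylselanyl)propyl]-4-methyl-4-R*-cyclopent-2-en-1-one (both carbinol epimers; new group cis to the C4 methyl) | CC(C)=C[C@H](c1c(OCc2ccccc2)cc(OCc2ccccc2)cc1OCc1ccccc1)[C@@]1(C)C=CC(=O)[C@@H]1C(O)C(C)(C)[Se]c1ccccc1 | intermediate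
24 | (4R,5R)-4-methyl-5-(2-methylprop-1-en-1-yl)-4-R*-cyclopent-2-en-1-one | CC(C)=C[C@H](c1c(OCc2ccccc2)cc(OCc2ccccc2)cc1OCc1ccccc1)[C@@]1(C)C=CC(=O)[C@@H]1C=C(C)C | intermediate
25 | (2R,3R)-3-methyl-2-(2-methylprop-1-en-1-yl)-3-R*-cyclopentan-1-one | CC(C)=C[C@H](c1c(OCc2ccccc2)cc(OCc2ccccc2)cc1OCc1ccccc1)[C@@]1(C)CCC(=O)[C@@H]1C=C(C)C | intermediate
26 | (1S,2R,3R)-3-methyl-2-(2-methylprop-1-en-1-yl)-3-R*-cyclopentan-1-ol (OH cis to the C2 alkenyl group) | CC(C)=C[C@H](c1c(OCc2ccccc2)cc(OCc2ccccc2)cc1OCc1ccccc1)[C@@]1(C)CC[C@H](O)[C@@H]1C=C(C)C | intermediate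
27 | bromoacetate of 26 | CC(C)=C[C@H](c1c(OCc2ccccc2)cc(OCc2ccccc2)cc1OCc1ccccc1)[C@@]1(C)CC[C@H](OC(=O)CBr)[C@@H]1C=C(C)C | intermediate
28 | diazoacetate of 26 | CC(C)=C[C@H](c1c(OCc2ccccc2)cc(OCc2ccccc2)cc1OCc1ccccc1)[C@@]1(C)CC[C@H](OC(=O)C=[N+]=[N-])[C@@H]1C=C(C)C | intermediate
29 | tricyclic lactone: δ-lactone O–C(=O) joining C1–O to Ca; Ca–H and Cb–H cis on a gem-dimethylcyclopropane (Ca R, Cb S); C1–O and C2–Cb cis on the cyclopentane and cis to the C3 methyl; C3 carries CH3 and R* | CC(C)=C[C@H](c1c(OCc2ccccc2)cc(OCc2ccccc2)cc1OCc1ccccc1)[C@@]1(C)CC[C@@H]2OC(=O)[C@@H]3[C@H]([C@H]12)C3(C)C | intermediate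
30 | diol: cyclopentan-1-ol (OH cis to the C2 substituent) whose C2 bears the cis-2-(hydroxymethyl)-3,3-dimethylcyclopropyl group (Ca R, Cb R); C3 carries CH3 and R* | OC[C@@H]1[C@H]([C@H]2[C@@H](O)CC[C@]2(C)[C@H](C=C(C)C)c2c(OCc3ccccc3)cc(OCc3ccccc3)cc2OCc2ccccc2)C1(C)C | intermediate
31 | keto aldehyde: cyclopentanone whose C2 bears the cis-2-formyl-3,3-dimethylcyclopropyl group; C3 carries CH3 and R* | O=C[C@@H]1[C@H]([C@H]2C(=O)CC[C@]2(C)[C@H](C=C(C)C)c2c(OCc3ccccc3)cc(OCc3ccccc3)cc2OCc2ccccc2)C1(C)C | intermediate
32 | (E)-enone: as 31 with Ca–CH=CH–C(=O)CH3 in place of Ca–CHO | CC(=O)/C=C/[C@@H]1[C@H]([C@H]2C(=O)CC[C@]2(C)[C@H](C=C(C)C)c2c(OCc3ccccc3)cc(OCc3ccccc3)cc2OCc2ccccc2)C1(C)C | intermediate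
33 | tri-O-benzyl diketone: target skeleton with Ar = 2,4,6-tris(benzyloxy)phenyl and CH=CMe2 on C1′ | CC(=O)CC[C@@H]1[C@H]([C@H]2C(=O)CC[C@]2(C)[C@H](C=C(C)C)c2c(OCc3ccccc3)cc(OCc3ccccc3)cc2OCc2ccccc2)C1(C)C | intermediate
34 | bis-deformyl macrocarpal N (2,4,6-trihydroxyphenyl, isobutyl on C1′) | CC(=O)CC[C@@H]1[C@H]([C@H]2C(=O)CC[C@]2(C)[C@H](CC(C)C)c2c(O)cc(O)cc2O)C1(C)C | intermediate
35 | bis(N,N-dimethyliminium) dichloride at the two free ring positions of 34 | CC(=O)CC[C@@H]1[C@H]([C@H]2C(=O)CC[C@]2(C)[C@H](CC(C)C)c2c(O)c(C=[N+](C)C)c(O)c(C=[N+](C)C)c2O)C1(C)C.[Cl-].[Cl-] | intermediate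
36 | macrocarpal N (Ca R, Cb R, C2 R, C3 R, C1′ S) | CC(=O)CC[C@@H]1[C@H]([C@H]2C(=O)CC[C@]2(C)[C@H](CC(C)C)c2c(O)c(C=O)c(O)c(C=O)c2O)C1(C)C | target

**Step count.** Total: 23 steps. Longest linear sequence: 21 steps (1–5, 7–10, 12–23); steps 6 and 11 are one-step side branches.

**Steps most likely to fail**

First, step 7. The α-deprotonation of the neopentyl-type carbamate may be slow, the crowded boronate complex may form reversibly, and the diamine may be mismatched with the C3 stereocentre; each would erode or prevent the stereospecific aryl transfer. The fallback replaces the 1,2-metallate shift by a cationic benzylic substitution and sets out from aldehyde 5. Addition of aryllithium 9 (THF, −78 °C) should give the benzylic alcohol [(S)-7-methyl-1,4-dioxaspiro[4.4]nonan-7-yl][2,4,6-tris(benzyloxy)phenyl]methanol F1 as a mixture of carbinol epimers. Ionisation of this very electron-rich benzylic alcohol with BF3·OEt2 in the presence of potassium (2-methylprop-1-en-1-yl)trifluoroborate (CH2Cl2–MeCN, −40 °C) should give 16 together with its C1′ epimer (S)-7-methyl-7-{(R)-3-methyl-1-[2,4,6-tris(benzyloxy)phenyl]but-2-en-1-yl}-1,4-dioxaspiro[4.4]nonane F2. Here stereocontrol is given up and the epimers are separated by chromatography; the route is rejoined at 16.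

Second, step 3. Hydride may migrate instead of the ring carbon (giving the 2-methylcyclohexanone ketal), the aluminium Lewis acid may open the dioxolane, or stepwise ionisation may erode the transfer of configuration. The fallback is a halohydrin contraction by double inversion and sets out from alkene 3. Epoxidation with the D-fructose-derived Shi ketone should give the enantiomeric epoxide (1S,6R)-1-methyl-7-oxabicyclo[4.1.0]heptan-3-one ethylene ketal F3. MgBr2·OEt2 (Et2O, 0 °C) should open it at the tertiary carbon with inversion to the trans-bromohydrin (1R,2R)-2-bromo-4,4-(ethylenedioxy)-2-methylcyclohexan-1-ol F4. Deprotonation with EtMgBr and warming in benzene should make the ring CH2 displace bromide from the opposite face, so the two inversions deliver the same (S)-aldehyde 5, where the route is rejoined.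

Third, step 12. The C–C bond between two neopentyl-type carbons may not form or may revert by retro-aldol on work-up, and proton exchange may return the enone. The fallback replaces aldol/elimination by cross-coupling and sets out from enone 19: palladium-catalysed α′-alkenylation of its lithium enolate with 1-bromo-2-methylprop-1-ene (LiHMDS, Pd2(dba)3, a bulky trialkylphosphine, toluene) should lead directly to dienone 24, where the route is rejoined; no new compound is made on the way.

Further compounds
F1 | step 7 | [(S)-7-methyl-1,4-dioxaspiro[4.4]nonan-7-yl][2,4,6-tris(benzyloxy)phenyl]methanol (carbinol epimers) | OC(c1c(OCc2ccccc2)cc(OCc2ccccc2)cc1OCc1ccccc1)[C@@]1(C)CCC2(C1)OCCO2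
F2 | step 7 | (S)-7-methyl-7-{(R)-3-methyl-1-[2,4,6-tris(benzyloxy)phenyl]but-2-en-1-yl}-1,4-dioxaspiro[4.4]nonane | CC(C)=C[C@@H](c1c(OCc2ccccc2)cc(OCc2ccccc2)cc1OCc1ccccc1)[C@@]1(C)CCC2(C1)OCCO2
F3 | step 3 | (1S,6R)-1-methyl-7-oxabicyclo[4.1.0]heptan-3-one ethylene ketal | C[C@@]12O[C@@H]1CCC3(C2)OCCO3
F4 | step 3 | (1R,2R)-2-bromo-4,4-(ethylenedioxy)-2-methylcyclohexan-1-ol | C[C@@]1(Br)CC2(CC[C@H]1O)OCCO2
F0 | step 12 | none | none
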